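**Plan**

- Numbering used throughout: lactone O1, C2 (C=O), C3 (Me), C4 (OH), C5 (ylidene carbon), then the chain from C6 (vinyl CH) and C7 (stereocentre) to C14 (CH2 on the furan).
- Cuts, in retrosynthetic order: O4–CH3 (mask of the tetronic acid); then O1–C5, because the Z enol lactone with O1 on C5 and the C6–H next to C7 is the anti adduct of the C2 carboxylate across a C5≡C6 alkyne; then C3–C4, C4–C5 and C5–C6 of the enynoic acid; C10–C11; C8–C9; C12–CH3 and C14–furan; the CH2 between the furans.
- Forward: the two furans are joined and grown into an (E)-alkenyl iodide (steps 1–5); a chiral pentenoate (step 6) is attached by B-alkyl Suzuki coupling (step 7); the ester end is built into the 3-methoxy-2-en-4-ynoic acid (steps 8–14); the butenolide, the only ring made, closes in step 15; demethylation ends the route.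
- Stereochemistry: C7 is bought with methyl (R)-3-bromo-2-methylpropanoate and never takes part in bond formation; E at C11=C12 comes from syn carboalumination and stereoretentive couplings; Z at C5=C6 from the anti addition in step 15.

Key step: step 15

Remark: 12 is the commercial bromo ester of the Roche ester series; carbinol 4, aldol 24 and keto ester 25 are carried as stereoisomer mixtures at centres that are destroyed later.

Step 1
Reactants: 1 3-bromofuran; 2 4-bromofuran-2-carbaldehyde
Product: 4 racemic (4-bromofuran-2-yl)(furan-3-yl)methanol, via furan-3-yllithium 3 (not isolated)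
Conditions: n-BuLi, THF, −78 °C; then 2, −78 °C; aq. NH4Cl
Reagents that add atoms: none
Why: Bromine–lithium exchange at −78 °C gives the 3-lithiofuran without migration to C2, and its 1,2-addition to the aldehyde (organolithium carbonyl addition) is far faster than exchange with the ring bromide of 2; the carbinol centre is racemic and disappears in step 2.

Step 2
Reactants: 4 racemic (4-bromofuran-2-yl)(furan-3-yl)methanol
Product: 5 4-bromo-2-(furan-3-ylmethyl)furan
Conditions: Et3SiH (3 equiv), CF3CO2H, CH2Cl2, −20 → 0 °C, 4 added slowly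
Reagents that add atoms: none
Why: Ionic hydrogenation of a diheteroaryl carbinol: the cation stabilised by both furans forms at low temperature and is reduced by excess silane before it can alkylate another furan.

Step 3
Reactants: 5 4-bromo-2-(furan-3-ylmethyl)furan; 6 (4-bromobut-1-yn-1-yl)trimethylsilane
Product: 8 {4-[5-(furan-3-ylmethyl)furan-3-yl]but-1-yn-1-yl}trimethylsilane, via zinc reagent 7 (not isolated)
Conditions: 6, Zn dust, LiCl, THF, 50 °C; then 5, Pd(OAc)2 (2 mol %), SPhos (4 mol %), THF, rt
Reagents that add atoms: none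
Why: Negishi sp3–sp2 cross-coupling: LiCl-promoted zinc insertion gives the homopropargylic zinc reagent, which couples with the heteroaryl bromide at zerovalent palladium carrying a bulky biarylphosphine faster than β-hydride elimination, the silyl cap keeping the alkyne C–H away from the organometallic.

Step 4
Reactants: 8 {4-[5-(furan-3-ylmethyl)furan-3-yl]but-1-yn-1-yl}trimethylsilane
Product: 9 4-(but-3-yn-1-yl)-2-(furan-3-ylmethyl)furan
Conditions: K2CO3 (cat.), MeOH, rt
Reagents that add atoms: none
Why: Carbonate-catalysed methanolysis of the alkynyl C–Si bond (protodesilylation) is selective and touches nothing else in 8.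

Step 5
Reactants: 9 4-(but-3-yn-1-yl)-2-(furan-3-ylmethyl)furan
Product: 11 2-(furan-3-ylmethyl)-4-[(3E)-4-iodo-3-methylbut-3-en-1-yl]furan, via alkenylalane 10 (not isolated)
Conditions: Me3Al, Cp2ZrCl2 (20 mol %), CH2Cl2, 0 °C → rt; then I2, THF, −30 → 0 °C
Reagents that add atoms: trimethylaluminium C[Al](C)C; iodine [I][I]
Why: Zirconium-catalysed carboalumination (Negishi methylalumination) adds methyl and aluminium syn across the terminal alkyne with methyl on the internal carbon, and iodinolysis of the C–Al bond with retention fixes the E geometry of the future C11=C12 alkene.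

Step 6
Reactants: 12 methyl (R)-3-bromo-2-methylpropanoate; 13 bromoethene
Product: 15 methyl (S)-2-methylpent-4-enoate, via zinc reagent 14 (not isolated)
Conditions: 12, Zn dust, LiCl, THF, 50 °C; then 13 (1 M in THF), Pd(PPh3)4 (3 mol %), rt
Reagents that add atoms: none
Why: Zinc insertion into the primary bromide gives a configurationally stable β-zincio ester (the stereocentre is not involved) and Negishi coupling with vinyl bromide at zerovalent palladium forms C8–C9, so C7 keeps the configuration bought with 12.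

Step 7
Reactants: 15 methyl (S)-2-methylpent-4-enoate; 11 2-(furan-3-ylmethyl)-4-[(3E)-4-iodo-3-methylbut-3-en-1-yl]furan
Product: 17 methyl (2S,6E)-9-[5-(furan-3-ylmethyl)furan-3-yl]-2,7-dimethylnon-6-enoate, via alkylborane 16 (not isolated)
Conditions: 15, 9-BBN-H, THF, 0 °C → rt; then 11, Pd(dppf)Cl2·CH2Cl2 (5 mol %), Ph3As, Cs2CO3, DMF–H2O, rt
Reagents that add atoms: none
Why: B-alkyl Suzuki–Miyaura coupling: 9-BBN-H hydroborates the terminal alkene at C10 without reducing the ester, and the primary alkyl group is transferred to the alkenyl iodide with retention of the E geometry under mild aqueous base that does not enolise the ester.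

Step 8
Reactants: 17 methyl (2S,6E)-9-[5-(furan-3-ylmethyl)furan-3-yl]-2,7-dimethylnon-6-enoate
Product: 18 (2S,6E)-9-[5-(furan-3-ylmethyl)furan-3-yl]-2,7-dimethylnon-6-enal
Conditions: i-Bu2AlH (1.1 equiv), CH2Cl2, −78 °C; MeOH, then aq. KNaC4H4O6; used crude
Reagents that add atoms: none
Why: Partial reduction of a methyl ester with i-Bu2AlH at −78 °C stops at the aluminium hemiacetal, which releases the aldehyde only on work-up, so the α-stereocentre never meets base.

Step 9
Reactants: 18 (2S,6E)-9-[5-(furan-3-ylmethyl)furan-3-yl]-2,7-dimethylnon-6-enal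
Product: 19 4-[(3E,8S)-10,10-dibromo-3,8-dimethyldeca-3,9-dien-1-yl]-2-(furan-3-ylmethyl)furan
Conditions: CBr4, PPh3, 2,6-lutidine, CH2Cl2, 0 °C
Reagents that add atoms: carbon tetrabromide BrC(Br)(Br)Br
Why: Corey–Fuchs (Ramirez) dibromoolefination is a Wittig-type reaction run without any base strong enough to enolise the α-branched aldehyde, and lutidine buffers the HBr traces that would harm the furans.

Step 10
Reactants: 19 4-[(3E,8S)-10,10-dibromo-3,8-dimethyldeca-3,9-dien-1-yl]-2-(furan-3-ylmethyl)furan
Product: 21 (4S,8E)-11-[5-(furan-3-ylmethyl)furan-3-yl]-4,9-dimethylundec-8-en-2-ynal, via lithium acetylide 20 (not isolated)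
Conditions: n-BuLi (2.1 equiv), THF, −78 °C; then DMF, −78 °C → rt; inverse quench into aq. KH2PO4, 0 °C
Reagents that add atoms: N,N-dimethylformamide CN(C)C=O
Why: Second stage of the Corey–Fuchs alkyne synthesis: bromine–lithium exchange, 1,2-shift and deprotonation give the lithium acetylide, which DMF formylates, and the buffered inverse quench keeps the liberated dimethylamine from adding to the ynal.

Step 11
Reactants: 21 (4S,8E)-11-[5-(furan-3-ylmethyl)furan-3-yl]-4,9-dimethylundec-8-en-2-ynal; 22 methyl propanoate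
Product: 24 methyl (6S,10E)-13-[5-(furan-3-ylmethyl)furan-3-yl]-3-hydroxy-2,6,11-trimethyltridec-10-en-4-ynoate, via ester enolate 23 (not isolated)
Conditions: 22, LiN(i-Pr)2, THF, −78 °C; then 21, −78 °C; aq. NH4Cl
Reagents that add atoms: none
Why: Aldol addition of a lithium ester enolate to an ynal is a fast 1,2-addition at −78 °C; the two new stereocentres form unselectively, which is of no consequence because both are erased in steps 12 and 13.

Step 12
Reactants: 24 methyl (6S,10E)-13-[5-(furan-3-ylmethyl)furan-3-yl]-3-hydroxy-2,6,11-trimethyltridec-10-en-4-ynoate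
Product: 25 methyl (6S,10E)-13-[5-(furan-3-ylmethyl)furan-3-yl]-2,6,11-trimethyl-3-oxotridec-10-en-4-ynoate
Conditions: Dess–Martin periodinane (1.2 equiv), pyridine, CH2Cl2, 0 °C → rt
Reagents that add atoms: none
Why: Dess–Martin oxidation of the propargylic β-hydroxy ester to the 3-oxo-4-ynoate runs under buffered, non-aqueous conditions that neither cyclise the keto ester nor affect the furans and the alkene.

Step 13
Reactants: 25 methyl (6S,10E)-13-[5-(furan-3-ylmethyl)furan-3-yl]-2,6,11-trimethyl-3-oxotridec-10-en-4-ynoate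
Product: 27 methyl (2E,6S,10E)-13-[5-(furan-3-ylmethyl)furan-3-yl]-3-methoxy-2,6,11-trimethyltrideca-2,10-dien-4-ynoate, via potassium enolate 26 (not isolated)
Conditions: KN(SiMe3)2, 18-crown-6, THF–DMPU, −78 °C; then Me2SO4, −78 → 0 °C
Reagents that add atoms: dimethyl sulfate COS(=O)(=O)OC
Why: O-alkylation of a β-keto ester enolate: the crown-ether-separated potassium enolate reacts with the hard electrophile Me2SO4 at the ketone oxygen and through the conformer with the oxyanion anti to the ester carbonyl, which should give the E enol ether (ester cis to the slim alkyne), also the thermodynamically preferred isomer.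

Step 14
Reactants: 27 methyl (2E,6S,10E)-13-[5-(furan-3-ylmethyl)furan-3-yl]-3-methoxy-2,6,11-trimethyltrideca-2,10-dien-4-ynoate
Product: 28 (2E,6S,10E)-13-[5-(furan-3-ylmethyl)furan-3-yl]-3-methoxy-2,6,11-trimethyltrideca-2,10-dien-4-ynoic acid
Conditions: LiOH·H2O, THF–MeOH–H2O, rt; then 0.5 M HCl to pH 3, 0 °C
Reagents that add atoms: lithium hydroxide [Li+].[OH-]
Why: Saponification of the methyl ester at room temperature, the enol ether (a vinylogous carbonate) being inert to hydroxide and cold dilute acid sufficing to liberate the acid without harming enol ether or furans.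

Step 15
Reactants: 28 (2E,6S,10E)-13-[5-(furan-3-ylmethyl)furan-3-yl]-3-methoxy-2,6,11-trimethyltrideca-2,10-dien-4-ynoic acid
Product: 29 (5Z)-5-{(2S,6E)-9-[5-(furan-3-ylmethyl)furan-3-yl]-2,7-dimethylnon-6-en-1-ylidene}-4-methoxy-3-methylfuran-2(5H)-one
Conditions: Ag2CO3 (10 mol %), DMF, rt, dark
Reagents that add atoms: none
Why: Ag2CO3 turns the acid into its silver carboxylate and monovalent silver π-activates the C5≡C6 alkyne; the carboxylate oxygen, held cis to the alkyne by the E enol ether, attacks C5 on the face opposite the metal, and protonolysis of the resulting alkenylsilver with retention frees the catalyst. The closest known reaction type is the silver-catalysed cycloisomerisation of (Z)-2-en-4-ynoic acids to (Z)-γ-alkylidenebutenolides. The butenolide ring closes in the 5-exo-dig mode by forming O1–C5. No stereocentre is created: the Z geometry of C5=C6 follows from the anti addition (hydrogen ends trans to O1, the C7 chain cis), and C7 is untouched under these neutral conditions. The step needs 5-exo over 6-endo closure; the C4 methoxy group feeds electron density into the acrylate and so weakens the conjugate activation of C6, the soft carbophilic metal favours exo attack, and the branched C7 substituent shields C6.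

Step 16
Reactants: 29 (5Z)-5-{(2S,6E)-9-[5-(furan-3-ylmethyl)furan-3-yl]-2,7-dimethylnon-6-en-1-ylidene}-4-methoxy-3-methylfuran-2(5H)-one
Product: 30 (5Z)-5-{(2S,6E)-9-[5-(furan-3-ylmethyl)furan-3-yl]-2,7-dimethylnon-6-en-1-ylidene}-4-hydroxy-3-methylfuran-2(5H)-one
Conditions: NaSEt (3 equiv), DMF, 70 °C; then cold 0.5 M HCl
Reagents that add atoms: none
Why: SN2 demethylation of a vinylogous methyl ester by a soft thiolate: the tetronate is a leaving group comparable to a carboxylate, and the anion formed protects the ring from further attack until acidification releases 30.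

**Compound list**

1 | 3-bromofuran | Brc1ccoc1 | starting material
2 | 4-bromofuran-2-carbaldehyde | O=Cc1cc(Br)co1 | starting material
3 | furan-3-yllithium | [Li]c1ccoc1 | intermediate
4 | racemic (4-bromofuran-2-yl)(furan-3-yl)methanol | OC(c1cc(Br)co1)c1ccoc1 | intermediate
5 | 4-bromo-2-(furan-3-ylmethyl)furan | Brc1coc(Cc2ccoc2)c1 | intermediate
6 | (4-bromobut-1-yn-1-yl)trimethylsilane | C[Si](C)(C)C#CCCBr | starting material
7 | [4-(trimethylsilyl)but-3-yn-1-yl]zinc bromide | C[Si](C)(C)C#CCC[Zn]Br | intermediate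
8 | {4-[5-(furan-3-ylmethyl)furan-3-yl]but-1-yn-1-yl}trimethylsilane | C[Si](C)(C)C#CCCc1coc(Cc2ccoc2)c1 | intermediate
9 | 4-(but-3-yn-1-yl)-2-(furan-3-ylmethyl)furan | C#CCCc1coc(Cc2ccoc2)c1 | intermediate
10 | {(1E)-4-[5-(furan-3-ylmethyl)furan-3-yl]-2-methylbut-1-en-1-yl}dimethylalane | C[Al](C)/C=C(\C)CCc1coc(Cc2ccoc2)c1 | intermediate
11 | 2-(furan-3-ylmethyl)-4-[(3E)-4-iodo-3-methylbut-3-en-1-yl]furan | I/C=C(\C)CCc1coc(Cc2ccoc2)c1 | intermediate
12 | methyl (R)-3-bromo-2-methylpropanoate | COC(=O)[C@@H](C)CBr | starting material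
13 | bromoethene (vinyl bromide) | C=CBr | starting material
14 | [(2R)-3-methoxy-2-methyl-3-oxopropyl]zinc bromide | COC(=O)[C@@H](C)C[Zn]Br | intermediate
15 | methyl (S)-2-methylpent-4-enoate | COC(=O)[C@@H](C)CC=C | intermediate
16 | methyl (2S)-5-(9-borabicyclo[3.3.1]nonan-9-yl)-2-methylpentanoate | COC(=O)[C@@H](C)CCCB1C2CCCC1CCC2 | intermediate
17 | methyl (2S,6E)-9-[5-(furan-3-ylmethyl)furan-3-yl]-2,7-dimethylnon-6-enoate | COC(=O)[C@@H](C)CCC/C=C(\C)CCc1coc(Cc2ccoc2)c1 | intermediate
18 | (2S,6E)-9-[5-(furan-3-ylmethyl)furan-3-yl]-2,7-dimethylnon-6-enal | O=C[C@@H](C)CCC/C=C(\C)CCc1coc(Cc2ccoc2)c1 | intermediate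
19 | 4-[(3E,8S)-10,10-dibromo-3,8-dimethyldeca-3,9-dien-1-yl]-2-(furan-3-ylmethyl)furan | BrC(Br)=C[C@@H](C)CCC/C=C(\C)CCc1coc(Cc2ccoc2)c1 | intermediate
20 | [(3S,7E)-10-[5-(furan-3-ylmethyl)furan-3-yl]-3,8-dimethyldec-7-en-1-yn-1-yl]lithium | [Li]C#C[C@@H](C)CCC/C=C(\C)CCc1coc(Cc2ccoc2)c1 | intermediate
21 | (4S,8E)-11-[5-(furan-3-ylmethyl)furan-3-yl]-4,9-dimethylundec-8-en-2-ynal | O=CC#C[C@@H](C)CCC/C=C(\C)CCc1coc(Cc2ccoc2)c1 | intermediate
22 | methyl propanoate | CCC(=O)OC | starting material
23 | lithium 1-methoxyprop-1-en-1-olate (enolate of methyl propanoate) | CC=C(OC)O[Li] | intermediate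
24 | methyl (6S,10E)-13-[5-(furan-3-ylmethyl)furan-3-yl]-3-hydroxy-2,6,11-trimethyltridec-10-en-4-ynoate (diastereomer mixture at C2 and C3) | COC(=O)C(C)C(O)C#C[C@@H](C)CCC/C=C(\C)CCc1coc(Cc2ccoc2)c1 | intermediate
25 | methyl (6S,10E)-13-[5-(furan-3-ylmethyl)furan-3-yl]-2,6,11-trimethyl-3-oxotridec-10-en-4-ynoate (C2 epimers) | COC(=O)C(C)C(=O)C#C[C@@H](C)CCC/C=C(\C)CCc1coc(Cc2ccoc2)c1 | intermediate
26 | potassium enolate of keto ester 25 | COC(=O)C(C)=C([O-])C#C[C@@H](C)CCC/C=C(\C)CCc1coc(Cc2ccoc2)c1.[K+] | intermediate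
27 | methyl (2E,6S,10E)-13-[5-(furan-3-ylmethyl)furan-3-yl]-3-methoxy-2,6,11-trimethyltrideca-2,10-dien-4-ynoate | COC(=O)/C(C)=C(OC)\C#C[C@@H](C)CCC/C=C(\C)CCc1coc(Cc2ccoc2)c1 | intermediate
28 | (2E,6S,10E)-13-[5-(furan-3-ylmethyl)furan-3-yl]-3-methoxy-2,6,11-trimethyltrideca-2,10-dien-4-ynoic acid | OC(=O)/C(C)=C(OC)\C#C[C@@H](C)CCC/C=C(\C)CCc1coc(Cc2ccoc2)c1 | intermediate
29 | (5Z)-5-{(2S,6E)-9-[5-(furan-3-ylmethyl)furan-3-yl]-2,7-dimethylnon-6-en-1-ylidene}-4-methoxy-3-methylfuran-2(5H)-one | CC1=C(OC)/C(=C/[C@@H](C)CCC/C=C(\C)CCc2coc(Cc3ccoc3)c2)OC1=O | intermediate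
30 | (5Z)-5-{(2S,6E)-9-[5-(furan-3-ylmethyl)furan-3-yl]-2,7-dimethylnon-6-en-1-ylidene}-4-hydroxy-3-methylfuran-2(5H)-one | CC1=C(O)/C(=C/[C@@H](C)CCC/C=C(\C)CCc2coc(Cc3ccoc3)c2)OC1=O | target

**Count**

Total steps: 16. Longest linear sequence: 15 steps (steps 1–5 and 7–16).

**Steps most likely to fail**

Step 13. Methylation may occur at C3 (carbon) instead of oxygen, the enol ether may form with the ester trans to the alkyne, or the enolate may cyclise onto the ynone before it is trapped. The fallback sets out from 24 and comes back at 30; it keeps the C4 oxygen at the alcohol level so that no enol ether geometry is needed. Aldol 24 is saponified (LiOH, THF–H2O, 0 °C) to the 3-hydroxy-4-ynoic acid F1. Under Ag2CO3 catalysis F1 should undergo the same anti 5-exo-dig closure of O1–C5, now on a non-conjugated pent-4-ynoic acid for which 6-endo attack does not compete, giving the (Z)-ylidene hydroxy lactone F2. Oxidation of the C4 carbinol of F2 with Dess–Martin periodinane gives the β-keto lactone, which is tetronic acid 30.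

Step 15. The carboxylate may attack C6 (6-endo closure to the 2-pyranone), or turnover may stall through binding of silver to the electron-rich enol ether and furans. The fallback sets out from 18 and comes back at 29 by the classical vinylogous aldol–dehydration. 4-Methoxy-3-methylfuran-2(5H)-one F3, obtained from commercial 3-methyltetronic acid with Me2SO4 and K2CO3, is deprotonated at C5 with LiN(i-Pr)2 at −78 °C to the lithium furanolate F4. F4 adds to aldehyde 18 to give the carbinol F5. Mesylation (MsCl, Et3N) to the mesylate F6 and elimination with DBU should give 29, the Z isomer being the thermodynamically favoured one.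

Step 16. The thiolate may add to C6 or to the lactone carbonyl of the dienyl enol lactone, the exocyclic alkene may isomerise, or dealkylation may stay incomplete at a temperature the product tolerates. The fallback sets out from 25 and comes back at 30, with a fluoride-labile group on O4 in place of methyl. The potassium enolate 26 is alkylated with 2-(trimethylsilyl)ethoxymethyl chloride to the SEM enol ether ester F7. F7 is saponified to the SEM acid F8, which is cyclised with Ag2CO3 to the SEM tetronate F9. n-Bu4NF in THF at room temperature then releases 30.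

**Further compounds**

F1 | step 13 | (6S,10E)-13-[5-(furan-3-ylmethyl)furan-3-yl]-3-hydroxy-2,6,11-trimethyltridec-10-en-4-ynoic acid | OC(=O)C(C)C(O)C#C[C@@H](C)CCC/C=C(\C)CCc1coc(Cc2ccoc2)c1
F2 | step 13 | (5Z)-5-{(2S,6E)-9-[5-(furan-3-ylmethyl)furan-3-yl]-2,7-dimethylnon-6-en-1-ylidene}-4-hydroxy-3-methyloxolan-2-one | CC1C(O)/C(=C/[C@@H](C)CCC/C=C(\C)CCc2coc(Cc3ccoc3)c2)OC1=O
F3 | step 15 | 4-methoxy-3-methylfuran-2(5H)-one | COC1=C(C)C(=O)OC1
F4 | step 15 | lithium 4-methoxy-3-methylfuran-2-olate | [Li]Oc1occ(OC)c1C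
F5 | step 15 | 5-{(2S,6E)-9-[5-(furan-3-ylmethyl)furan-3-yl]-1-hydroxy-2,7-dimethylnon-6-en-1-yl}-4-methoxy-3-methylfuran-2(5H)-one | COC1=C(C)C(=O)OC1C(O)[C@@H](C)CCC/C=C(\C)CCc2coc(Cc3ccoc3)c2
F6 | step 15 | (2S,6E)-9-[5-(furan-3-ylmethyl)furan-3-yl]-1-(3-methoxy-4-methyl-5-oxo-2,5-dihydrofuran-2-yl)-2,7-dimethylnon-6-en-1-yl methanesulfonate | COC1=C(C)C(=O)OC1C(OS(C)(=O)=O)[C@@H](C)CCC/C=C(\C)CCc2coc(Cc3ccoc3)c2
F7 | step 16 | methyl (2E,6S,10E)-13-[5-(furan-3-ylmethyl)furan-3-yl]-2,6,11-trimethyl-3-{[2-(trimethylsilyl)ethoxy]methoxy}trideca-2,10-dien-4-ynoate | COC(=O)/C(C)=C(OCOCC[Si](C)(C)C)\C#C[C@@H](C)CCC/C=C(\C)CCc1coc(Cc2ccoc2)c1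
F8 | step 16 | (2E,6S,10E)-13-[5-(furan-3-ylmethyl)furan-3-yl]-2,6,11-trimethyl-3-{[2-(trimethylsilyl)ethoxy]methoxy}trideca-2,10-dien-4-ynoic acid | OC(=O)/C(C)=C(OCOCC[Si](C)(C)C)\C#C[C@@H](C)CCC/C=C(\C)CCc1coc(Cc2ccoc2)c1
F9 | step 16 | (5Z)-5-{(2S,6E)-9-[5-(furan-3-ylmethyl)furan-3-yl]-2,7-dimethylnon-6-en-1-ylidene}-3-methyl-4-{[2-(trimethylsilyl)ethoxy]methoxy}furan-2(5H)-one | CC1=C(OCOCC[Si](C)(C)C)/C(=C/[C@@H](C)CCC/C=C(\C)CCc2coc(Cc3ccoc3)c2)OC1=O
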